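**Retrosynthetic overview**

1. Ring labels: upper unit A (benzo), C (pyran), B (catechol); lower unit D (benzo), F (pyran), E (catechol). Ring F is made last, in one operation, from a ring-D phenol and a trans-3-aryl-2,3-epoxy aldehyde: ortho C-hydroxyalkylation by the magnesium phenoxide (C4a–C4), then O1–C2 ring closure by opening of the oxirane.
2. Enabling feature: in ring F, O1 and C4 hang from adjacent ring-D carbons (C8a, C4a); C4a is ortho to O1 and para to the C7 oxygen; C2 is benzylic to the electron-rich ring E; and the all-trans C2(aryl)/C3(OH)/C4(OH) array is the image of the epoxy aldehyde (CHO = C4, oxirane = C3–O and C2).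
3. Interflavanyl bond C4 (ring C)–C6 (ring D): intramolecular Friedel–Crafts alkylation through a temporary O3–Si(iPr)2–O tether to resorcinol, which enforces the 3,4-cis geometry. The resulting seven-membered silylene then masks O3 and the ring-D C7 oxygen during the key step.
4. Upper flavan-3,4-diol (rings A, C, B): the same annulation on 3-(benzyloxy)phenol. The epoxy aldehyde comes from 3,4-bis(benzyloxy)benzaldehyde by Wittig homologation and organocatalytic epoxidation.
5. Order of ring formation: ring C, then the temporary dioxasilepine ring, then ring F; desilylation and hydrogenolysis finish the synthesis.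

Key step: step 7

Remark on the chemistry (assumption): the 4-methyl ether of step 4 is drawn as its 4R epimer, but both C4 epimers are carried forward together because C4 becomes a planar cation in step 6.

**Route**

Step 1
Reactants: 1 3,4-bis(benzyloxy)benzaldehyde; 2 (triphenylphosphoranylidene)acetaldehyde
Product: 3 (E)-3-[3,4-bis(benzyloxy)phenyl]prop-2-enal
Conditions: toluene, 80 °C
Reagents that add atoms: none
Why: Wittig olefination with the stabilised formylmethylene ylide should give the E-enal, adding the two carbons that become C3 and C4 of each flavan unit.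

Step 2
Reactants: 3 (E)-3-[3,4-bis(benzyloxy)phenyl]prop-2-enal
Product: 4 (2R,3S)-3-[3,4-bis(benzyloxy)phenyl]oxirane-2-carbaldehyde
Conditions: (R)-2-{bis[3,5-bis(trifluoromethyl)phenyl][(trimethylsilyl)oxy]methyl}pyrrolidine (10 mol %), 35% aq. H2O2, CH2Cl2, rt; used without chromatography
Reagents that add atoms: hydrogen peroxide OO
Why: Iminium–enamine organocatalytic nucleophilic epoxidation of the enal, in which hydroperoxide adds to the β-carbon on the face left open by the diarylsilyloxymethyl group and the enamine closes the trans-oxirane, so that both stereocentres (2R,3S) are catalyst-controlled.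

Step 3
Reactants: 5 3-(benzyloxy)phenol; 4 (2R,3S)-3-[3,4-bis(benzyloxy)phenyl]oxirane-2-carbaldehyde
Product: 7 (2R,3S,4R)-7-(benzyloxy)-2-[3,4-bis(benzyloxy)phenyl]chromane-3,4-diol, via epoxy carbinol 6 (not isolated)
Conditions: EtMgBr (1.0 equiv), Et2O, 0 °C; solvent change to CH2Cl2; 4 (1.05 equiv), −30 °C to rt; pH 7 buffer
Reagents that add atoms: none
Why: Proposed new method: the bromomagnesium phenoxide of 5 should attack the aldehyde of 4 through its ortho carbon para to the benzyloxy group in a magnesium-templated cyclic transition state (closest known type: ortho-specific hydroxyalkylation of magnesium phenoxides with α-oxygenated aldehydes), after which the phenoxide oxygen opens the magnesium-activated oxirane at its benzylic carbon in the 6-endo mode with inversion (closest known type: cyclisation of o-hydroxyaryl epoxy carbinols derived from 2'-hydroxychalcone epoxides to flavan-3,4-diols), giving C2 as R (2,3-trans) with C3 taken from 4, while chelation should give 4R, although either C4 epimer serves because C4 is ionised in step 6.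

Step 4
Reactants: 7 (2R,3S,4R)-7-(benzyloxy)-2-[3,4-bis(benzyloxy)phenyl]chromane-3,4-diol
Product: 8 (2R,3S,4R)-7-(benzyloxy)-2-[3,4-bis(benzyloxy)phenyl]-4-methoxychroman-3-ol
Conditions: MeOH/CH2Cl2 (1:1), pyridinium p-toluenesulfonate (10 mol %), rt
Reagents that add atoms: methanol CO
Why: Acid-catalysed SN1 solvolysis should occur at C4 only, because the 4-hydroxyl is benzylic and para to the ring-A benzyloxy group whereas the 3-hydroxyl is not activated, which differentiates the two hydroxyls and installs the leaving group for step 6.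

Step 5
Reactants: 8 (2R,3S,4R)-7-(benzyloxy)-2-[3,4-bis(benzyloxy)phenyl]-4-methoxychroman-3-ol; 9 resorcinol
Product: 11 3-O-[(3-hydroxyphenoxy)di(propan-2-yl)silyl] ether of 8, via chlorosilyl ether 10 (not isolated)
Conditions: iPr2SiCl2 (3 equiv), imidazole, CH2Cl2, 0 °C to rt; volatiles removed in vacuo; then 9 (5 equiv), imidazole, THF, rt
Reagents that add atoms: dichlorodi(propan-2-yl)silane CC(C)[Si](Cl)(Cl)C(C)C
Why: Stepwise silyl ether formation (the secondary alcohol first, then a phenol used in excess so that only one resorcinol hydroxyl reacts) should give the mixed dialkoxysilane that serves as a temporary silicon tether between O3 and the future ring D.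

Step 6
Reactants: 11 3-O-[(3-hydroxyphenoxy)di(propan-2-yl)silyl] ether of 8
Product: 12 cyclic di(propan-2-yl)silylene (3-O to 2''-O) of (2R,3S,4S)-7-(benzyloxy)-2-[3,4-bis(benzyloxy)phenyl]-4-(2,4-dihydroxyphenyl)chroman-3-ol
Conditions: BF3·OEt2 (1.5 equiv), CH2Cl2 (2 mM), −78 to −20 °C
Reagents that add atoms: none
Why: Intramolecular Friedel–Crafts alkylation in which ionisation of the 4-methoxy group gives the ring-A-stabilised flavan-4-yl cation and the tethered resorcinol ring can reach C4 only by axial attack from the face of O3 (seven-membered dioxasilepine), which sets C4 as 3,4-cis and directs attack to the carbon ortho to the silyloxy group and para to the free hydroxyl, as in the tether-directed 3,4-cis flavanyl couplings known with diester linkers.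

Step 7
Reactants: 12 cyclic di(propan-2-yl)silylene of the 4-(2,4-dihydroxyphenyl)flavan-3-ol; 4 (2R,3S)-3-[3,4-bis(benzyloxy)phenyl]oxirane-2-carbaldehyde
Product: 14 cyclic di(propan-2-yl)silylene (upper-unit O3 to ring-D O7) of (2R,3S,4S)-7-(benzyloxy)-2-[3,4-bis(benzyloxy)phenyl]-4-{(2R,3S,4R)-2-[3,4-bis(benzyloxy)phenyl]-3,4,7-trihydroxychroman-6-yl}chroman-3-ol, via epoxy carbinol 13 (not isolated)
Conditions: EtMgBr (1.0 equiv), Et2O, 0 °C; solvent change to CH2Cl2; 4 (1.1 equiv), −30 °C to rt; pH 7 buffer
Reagents that add atoms: none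
Why: Proposed new method: the bromomagnesium phenoxide of 12 (its only free hydroxyl is the ring-D one para to the interflavanyl carbon) should attack the aldehyde carbon of 4 with its free ortho carbon C4a inside a magnesium-bridged six-membered transition state in which the metal also binds the oxirane oxygen, and the magnesium salt of epoxy carbinol 13 then closes ring F when the phenoxide oxygen O1 opens the metal-activated oxirane at the benzylic carbon C2. The closest known reaction types are the ortho-specific hydroxyalkylation of magnesium phenoxides with α-oxygenated aldehydes in non-coordinating solvents and the cyclisation of o-hydroxyaryl epoxy carbinols to flavan-3,4-diols; new is their union through an epoxy aldehyde, so that a phenol and a three-carbon unit give the whole heterocycle. Ring F closes by O1–C2 bond formation in a 6-endo-tet epoxide opening. C4 (R) is set by chelation control (attack on the aldehyde face next to the α-hydrogen of the magnesium chelate gives the syn epoxy carbinol and hence the 3,4-trans diol), C2 (R) by inversion at the oxirane carbon (a looser opening would lead through the chair with equatorial aryl to the same 2,3-trans isomer), and C3 (S) is carried over from 4. The step needs C- over O-alkylation and C4a over C8 (secured by the magnesium phenoxide in CH2Cl2, the para oxygen at C7 and the crowding of C8 between two oxygens), syn over anti addition (chelation of the oxirane oxygen), and 6-endo over 5-exo opening (secured by the 3,4-bis(benzyloxy)phenyl group, which stabilises positive charge at C2).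

Step 8
Reactants: 14 cyclic di(propan-2-yl)silylene of the penta-O-benzyl biflavanoid
Product: 15 (2R,3S,4S)-7-(benzyloxy)-2-[3,4-bis(benzyloxy)phenyl]-4-{(2R,3S,4R)-2-[3,4-bis(benzyloxy)phenyl]-3,4,7-trihydroxychroman-6-yl}chroman-3-ol
Conditions: Bu4NF (2.2 equiv), AcOH (2.2 equiv), THF, 0 °C
Reagents that add atoms: none
Why: Buffered fluoride desilylation should cleave both Si–O bonds of the silylene and free O3 and the ring-D C7 hydroxyl without acid that could ionise the benzylic 4-hydroxyl of ring F and without touching any stereocentre.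

Step 9
Reactants: 15 penta-O-benzyl biflavanoid
Product: 16 (2R,3S,4S)-2-(3,4-dihydroxyphenyl)-4-[(2R,3S,4R)-2-(3,4-dihydroxyphenyl)-3,4,7-trihydroxy-3,4-dihydro-2H-chromen-6-yl]-3,4-dihydro-2H-chromene-3,7-diol (CNP0280090.2)
Conditions: H2 (1 atm), Pd(OH)2/C, THF/MeOH (1:1), rt, neutral, stopped at complete debenzylation
Reagents that add atoms: none
Why: Catalytic hydrogenolysis should remove the five O-benzyl groups under neutral conditions, under which the C2–O1 bonds and the secondary benzylic 4-hydroxyl of ring F are cleaved far more slowly than primary benzyl ethers and no stereocentre is affected.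

**Compound list**

1 | 3,4-bis(benzyloxy)benzaldehyde | O=Cc1ccc(OCc2ccccc2)c(OCc2ccccc2)c1 | starting material
2 | (triphenylphosphoranylidene)acetaldehyde | O=CC=P(c1ccccc1)(c1ccccc1)c1ccccc1 | starting material
3 | (E)-3-[3,4-bis(benzyloxy)phenyl]prop-2-enal | O=C/C=C/c1ccc(OCc2ccccc2)c(OCc2ccccc2)c1 | intermediate
4 | (2R,3S)-3-[3,4-bis(benzyloxy)phenyl]oxirane-2-carbaldehyde | O=C[C@@H]1O[C@H]1c1ccc(OCc2ccccc2)c(OCc2ccccc2)c1 | intermediate
5 | 3-(benzyloxy)phenol | Oc1cccc(OCc2ccccc2)c1 | starting material
6 | (R)-[4-(benzyloxy)-2-hydroxyphenyl]{(2S,3S)-3-[3,4-bis(benzyloxy)phenyl]oxiran-2-yl}methanol (formed as its magnesium salt) | Oc1cc(OCc2ccccc2)ccc1[C@@H](O)[C@@H]1O[C@H]1c1ccc(OCc2ccccc2)c(OCc2ccccc2)c1 | intermediate (not isolated)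
7 | (2R,3S,4R)-7-(benzyloxy)-2-[3,4-bis(benzyloxy)phenyl]chromane-3,4-diol (tri-O-benzyl-mollisacacidin; 2,3-trans-3,4-trans) | C(c1ccccc1)Oc1ccc2c(c1)O[C@H](c1ccc(OCc3ccccc3)c(OCc3ccccc3)c1)[C@@H](O)[C@@H]2O | intermediate
8 | (2R,3S,4R)-7-(benzyloxy)-2-[3,4-bis(benzyloxy)phenyl]-4-methoxychroman-3-ol (C4 epimer also serviceable) | C(c1ccccc1)Oc1ccc2c(c1)O[C@H](c1ccc(OCc3ccccc3)c(OCc3ccccc3)c1)[C@@H](O)[C@@H]2OC | intermediate
9 | resorcinol (benzene-1,3-diol) | Oc1cccc(O)c1 | starting material
10 | 3-O-[chlorodi(propan-2-yl)silyl] ether of 8 | C(c1ccccc1)Oc1ccc2c(c1)O[C@H](c1ccc(OCc3ccccc3)c(OCc3ccccc3)c1)[C@@H](O[Si](Cl)(C(C)C)C(C)C)[C@@H]2OC | intermediate (not isolated)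
11 | 3-O-[(3-hydroxyphenoxy)di(propan-2-yl)silyl] ether of 8 | C(c1ccccc1)Oc1ccc2c(c1)O[C@H](c1ccc(OCc3ccccc3)c(OCc3ccccc3)c1)[C@@H](O[Si](C(C)C)(C(C)C)Oc1cccc(O)c1)[C@@H]2OC | intermediate
12 | cyclic di(propan-2-yl)silylene (3-O to 2''-O) of (2R,3S,4S)-7-(benzyloxy)-2-[3,4-bis(benzyloxy)phenyl]-4-(2,4-dihydroxyphenyl)chroman-3-ol (2,3-trans-3,4-cis; 4''-OH free) | C(c1ccccc1)Oc1ccc2c(c1)O[C@H](c1ccc(OCc3ccccc3)c(OCc3ccccc3)c1)[C@@H](O[Si]4(C(C)C)C(C)C)[C@H]2c1ccc(O)cc1O4 | intermediate
13 | 12 carrying at ring-D C5'' (ortho to the free hydroxyl) the group (R)-hydroxy{(2S,3S)-3-[3,4-bis(benzyloxy)phenyl]oxiran-2-yl}methyl (formed as its magnesium salt) | C(c1ccccc1)Oc1ccc2c(c1)O[C@H](c1ccc(OCc3ccccc3)c(OCc3ccccc3)c1)[C@@H](O[Si]4(C(C)C)C(C)C)[C@H]2c1cc([C@@H](O)[C@@H]5O[C@H]5c5ccc(OCc3ccccc3)c(OCc3ccccc3)c5)c(O)cc1O4 | intermediate (not isolated)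
14 | cyclic di(propan-2-yl)silylene (upper-unit O3 to ring-D O7) of 15 | C(c1ccccc1)Oc1ccc2c(c1)O[C@H](c1ccc(OCc3ccccc3)c(OCc3ccccc3)c1)[C@@H](O[Si]4(C(C)C)C(C)C)[C@H]2c1cc2c(cc1O4)O[C@H](c1ccc(OCc3ccccc3)c(OCc3ccccc3)c1)[C@@H](O)[C@@H]2O | intermediate
15 | (2R,3S,4S)-7-(benzyloxy)-2-[3,4-bis(benzyloxy)phenyl]-4-{(2R,3S,4R)-2-[3,4-bis(benzyloxy)phenyl]-3,4,7-trihydroxychroman-6-yl}chroman-3-ol | C(c1ccccc1)Oc1ccc2c(c1)O[C@H](c1ccc(OCc3ccccc3)c(OCc3ccccc3)c1)[C@@H](O)[C@H]2c1cc2c(cc1O)O[C@H](c1ccc(OCc3ccccc3)c(OCc3ccccc3)c1)[C@@H](O)[C@@H]2O | intermediate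
16 | (2R,3S,4S)-2-(3,4-dihydroxyphenyl)-4-[(2R,3S,4R)-2-(3,4-dihydroxyphenyl)-3,4,7-trihydroxy-3,4-dihydro-2H-chromen-6-yl]-3,4-dihydro-2H-chromene-3,7-diol (fisetinidol-(4β→6)-fisetinidol-4α-ol, CNP0280090.2) | Oc1ccc2c(c1)O[C@H](c1ccc(O)c(O)c1)[C@@H](O)[C@H]2c1cc2c(cc1O)O[C@H](c1ccc(O)c(O)c1)[C@@H](O)[C@@H]2O | target

**Step count**

Total steps: 9. Longest linear sequence: 9 steps (1 → 3 → 4 → 7 → 8 → 11 → 12 → 14 → 15 → 16); epoxy aldehyde 4 is used twice (steps 3 and 7).

**Steps most likely to fail**

1. Step 7 (proposed new method). Several processes could defeat it: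
   - C–C bond formation may be outrun by opening of the electron-rich oxirane (by bromide or by the phenoxide oxygen) or by hydride transfer from the product alkoxide to unreacted aldehyde.
   - Facial selectivity at the aldehyde may be poor if the oxirane oxygen does not chelate magnesium.
   - The ring closure may stall at the epoxy carbinol or take the 5-exo course.

   Fallback (known chemistry, ring F closed at the monomer stage and the units joined biomimetically): it sets out from 7. Hydrogenolysis (H2, Pd(OH)2/C, THF/MeOH) gives (2R,3S,4R)-2-(3,4-dihydroxyphenyl)chromane-3,4,7-triol, (+)-mollisacacidin F1. Its acid-catalysed self-condensation in dilute aqueous HCl at rt is a Friedel–Crafts alkylation of C6 of one molecule by the flavan-4-yl cation of another. It should give 16 beside its 4α-linked epimer and higher oligomers, from which 16 is separated on Sephadex LH-20. The route is rejoined at 16.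

2. Step 3 (proposed new method). The same processes as in step 7 apply on a simpler phenol, together with possible attack at the carbon between the two ring oxygens.

   Fallback (known chemistry, chalcone epoxide route): it sets out from 1 and comes back at 7.
   - Claisen–Schmidt condensation of 1 with commercial 1-[4-(benzyloxy)-2-hydroxyphenyl]ethanone (KOH, EtOH) gives (E)-1-[4-(benzyloxy)-2-hydroxyphenyl]-3-[3,4-bis(benzyloxy)phenyl]prop-2-en-1-one F2.
   - MOMCl and iPr2NEt give its 2'-O-methoxymethyl ether F3.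
   - Juliá–Colonna epoxidation (poly-L-leucine, urea–H2O2, DBU, THF) gives the (2R,3S)-epoxy ketone F4.
   - HCl in MeOH removes the methoxymethyl group, and the freed phenol opens the oxirane at the benzylic carbon to give (2R,3R)-7-(benzyloxy)-2-[3,4-bis(benzyloxy)phenyl]-3-hydroxychroman-4-one (tri-O-benzylfustin) F5.
   - NaBH4 (MeOH/THF, 0 °C) reduces the ketone to the 2,3-trans-3,4-trans diol 7.

3. Step 6. Intermolecular alkylation and oligomerisation may compete with the seven-membered ring closure. The Lewis acid may cleave the aryl silyl ether before ionisation, so that the untethered ring attacks with poor facial selectivity. Attack may also occur at the carbon between the two ring oxygens.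

   Fallback (untethered coupling, stereocontrol replaced by separation): it sets out from 8. Friedel–Crafts condensation with excess resorcinol 9 (BF3·OEt2, CH2Cl2–Et2O, 0 °C) gives both C4 epimers of the 4-(2,4-dihydroxyphenyl) adduct. The 3,4-cis isomer (2R,3S,4S)-7-(benzyloxy)-2-[3,4-bis(benzyloxy)phenyl]-4-(2,4-dihydroxyphenyl)chroman-3-ol F6 is separated by chromatography. Bridging of its 3-OH and 2''-OH with iPr2SiCl2 and imidazole at high dilution rejoins the route at 12.

**Further compounds**

F1 | step 7 | (2R,3S,4R)-2-(3,4-dihydroxyphenyl)chromane-3,4,7-triol, (+)-mollisacacidin | Oc1ccc2c(c1)O[C@H](c1ccc(O)c(O)c1)[C@@H](O)[C@@H]2O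
F2 | step 3 | (E)-1-[4-(benzyloxy)-2-hydroxyphenyl]-3-[3,4-bis(benzyloxy)phenyl]prop-2-en-1-one | O=C(/C=C/c1ccc(OCc2ccccc2)c(OCc2ccccc2)c1)c1ccc(OCc2ccccc2)cc1O
F3 | step 3 | (E)-1-[4-(benzyloxy)-2-(methoxymethoxy)phenyl]-3-[3,4-bis(benzyloxy)phenyl]prop-2-en-1-one | O=C(/C=C/c1ccc(OCc2ccccc2)c(OCc2ccccc2)c1)c1ccc(OCc2ccccc2)cc1OCOC
F4 | step 3 | [4-(benzyloxy)-2-(methoxymethoxy)phenyl]{(2R,3S)-3-[3,4-bis(benzyloxy)phenyl]oxiran-2-yl}methanone | O=C([C@@H]1O[C@H]1c1ccc(OCc2ccccc2)c(OCc2ccccc2)c1)c1ccc(OCc2ccccc2)cc1OCOC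
F5 | step 3 | (2R,3R)-7-(benzyloxy)-2-[3,4-bis(benzyloxy)phenyl]-3-hydroxychroman-4-one (tri-O-benzylfustin) | C(c1ccccc1)Oc1ccc2c(c1)O[C@H](c1ccc(OCc3ccccc3)c(OCc3ccccc3)c1)[C@@H](O)C2=O
F6 | step 6 | (2R,3S,4S)-7-(benzyloxy)-2-[3,4-bis(benzyloxy)phenyl]-4-(2,4-dihydroxyphenyl)chroman-3-ol | C(c1ccccc1)Oc1ccc2c(c1)O[C@H](c1ccc(OCc3ccccc3)c(OCc3ccccc3)c1)[C@@H](O)[C@H]2c1ccc(O)cc1O
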